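The numbers in the tables are simulated from invented constants; the scatter is artificial.

In the beta run, charged with 0.40 M of solid substrate, the target levelled off at a mean of 12.5% of that charge. In the alpha run, with twice the charge, it levelled off at 6.26%, half the percentage. So I replaced each flat stretch by its mean and multiplied by the charge. This gave the target ceiling Cp, the concentration of target once the readings go flat: 0.0501 M from alpha and 0.0502 M from beta. The mean cost little: the farthest alpha reading, 5.6%, lay 0.66 percentage points below it, against a scatter of 0.5 points.

| flask | solid substrate | partner | remark | time |
|---|---|---|---|---|
| alpha | 0.80 M | 2.8 M | run made earlier |  |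
| beta | 0.40 M | 2 M | run made earlier |  |
| flask | 0.80 M | 2.00 M |  | 15 d |

- alpha (time / d: solid substrate / %, target / %): 1.25: 44.4, 4.9; 2.00: 17.7, 5.1; 3.00: 0, 6.7; 5.00: 0, 6.5; 8.00: 0, 6.2; 12.0: 0.5, 5.6; 20.0: 0, 6.3
- beta (time / d: solid substrate / %, target / %): 1.67: 0.2, 11.4; 5.00: 0.2, 12.6; 8.00: 0, 12.6; 12.0: 0, 12.4; 20.0: 0, 12.6

(scatter of a reading: 0.5 percentage points)

- solid, in amounts per volume of the solution: solid substrate
- at the start none of the solid substrate is in solution
- what has only dissolved of solid substrate counts as not reacted
- the reaction counts as stopped when no species that holds the solid substrate changes by six tenths of a point or more over the second half of the time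

* the state of affairs at 15 d: stopped, and by what, or still going (for what has run out or reacted, a solid counts together with what of it has only dissolved) (it is still moving / all of the solid substrate has reacted / forward and back rates have come level / the partner has run out first)
* part of the solid substrate that has turned into other species by 15 d (what has only dissolved does not count)
* the target standing at 15 d, as a percentage of the solid substrate charged
* amount of target if the flask were left three thousand times as long, in percent of the solid substrate charged

I then went through alpha slowly. In the first 1.25 d the solid fell to 44.4% and the target reached 4.9%, already 78.3% of its mean plateau. Between then and 3.00 d the solid lost another 44 points, while the target gained 1.8 points. From there to 20.0 d the target stayed flat. The new flask has alpha's 0.80 M of solid and beta's 2.00 M of partner, so I took beta's Cp and divided it by the flask's charge, which gave 6.27% of target at 15 d and the same later. The solid readings show that solid vanished, not that what dissolved reacted, so I committed to no conversion.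

The forecast gave "all of the solid substrate has reacted", 100% conversion, 6.3% target and 6.3% in the long run, holding that “dissolution and reaction should finish within about 3–5 d, well before 15 d”.

The flask gave "the partner has run out first", with the partner at 0% by 1.50 d, conversion 83.9%, target 6.07%, and 6.07% in the long run.

    starting material → decomposition product (k = 1.20 × 10⁻⁴ h⁻¹)
    partner → second intermediate (k = 3.10 h⁻¹)
    starting material ⇌ open intermediate (K = 4.80, k = 0.270 h⁻¹)
    2 second intermediate → homo product (k = 0.680 M⁻¹ h⁻¹)
    open intermediate + second intermediate → target (k = 0.360 M⁻¹ h⁻¹)
    solid substrate ⇌ starting material, rate k6*(cs6 - [starting material]) while solid is left; crystals form when [starting material] > cs6 (solubility = 0.330 M, k = 0.0570 h⁻¹)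
    second intermediate → side product (k = 0.0120 h⁻¹)

The flask's target amounts to 0.0486 M, against my Cp of 0.0502 M. Its solid stood at 0% at 15.0 d, yet 16.1% remained as dissolved starting material, which counts as not reacted. The neighbouring flask differs from this flask in its 0.32 M of solid substrate, and Cp divided by that charge gave 15.7%. The neighbour's target stood at 15.0%, or 0.0480 M, with 69.8% of its charge as open intermediate.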